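I would not send your west figure, and this is the reckoning behind mine.

| flask | substrate | coupling partner | remark | time |
|---|---|---|---|---|
| zeta | 0.36 M | 1.9 equiv | run made earlier |  |
| beta | 0.36 M | 2.5 equiv | run made earlier |  |
| delta | 0.36 M | 4.5 equiv | run made earlier |  |
| south-west | 0.36 M | 4.00 equiv |  | 2.0 d |
| west | 0.36 M | 1.50 equiv |  | 2.0 d |

- zeta (time / h: double product / %, mono adduct / %): 6.00: 13.5, 41.5; 15.0: 19.8, 24.5; 20.0: 22.2, 19.2; 25.0: 22.2, 14.6; 30.0: 24.8, 13.6
- beta (time / h: double product / %, mono adduct / %): 3.00: 11.3, 45.0; 8.00: 19.7, 19.1; 15.0: 23.6, 8.2; 25.0: 25.1, 2.5; 30.0: 24.6, 1.8
- delta (time / h: double product / %, mono adduct / %): 6.00: 17.2, 2.0; 15.0: 18.6, 0; 20.0: 18.7, 0.1; 25.0: 20.2, 0; 30.0: 19.8, 0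

(each reading ± 1 percentage point)



1. which of these holds the largest part of the substrate at the end of south-west (substrate / triple product / mono adduct / double product)
2. which of these holds the largest part of the substrate at the end of west (substrate / triple product / mono adduct / double product)
3. double product at the end of west, in percent of the substrate charged

From first to last reading, the zeta and beta runs together gain 25 percentage points of double product while mono adduct falls by 71 points. That gives 0.346, which I call the double share: points of double product won per point of mono adduct lost, a selectivity read with the scatter of these readings.

My assumption is that each substrate takes one coupling partner to become mono adduct, and each mono adduct lost takes one more. West then has a surplus of 0.500 partner per substrate, which I take as used by 2.0 d. Surplus times share gives 17.3% double product in west. Mono adduct stays ahead there, near 50.0% before other losses.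

South-west lies close to the delta run, where double product reads 19.8% against 25.1% in beta. If triple product comes from double product, I take that fall of 5.3 points as a rough estimate of what it holds, less than the double product read in delta. So I say double product for south-west.

Your forecast says triple product for south-west and double product for west, at 38%, and adds: “Double versus triple there is a close call.” We differ on both flasks, and mine is the lower west figure.

The flask gives double product in south-west, 19.8% against 9.17% of triple product. West gives mono adduct at 31.1% among the four asked, with 17.6% of double product against my 17.3%.

    substrate + coupling partner → mono adduct (k = 3.91 /M/h)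
    coupling partner + mono adduct → double product (k = 0.171 /M/h)
    coupling partner + double product ⇌ triple product (K = 0.652 /M, k = 17.6 /M/h)
    coupling partner + mono adduct → over-reaction product (k = 0.400 /M/h)
    2 substrate → self-condensation product (k = 0.499 /M/h)

At the end of west the coupling partner stands at 0.753% of its charge, and over-reaction product, absent from your readings, holds 41.2%. Now cut the west flask to 0.600 equiv of coupling partner. The surplus as I reckoned it is then nil, so the double share predicts 0% double product. That flask ends with 1.68% double product and 48.8% mono adduct.

The runs were generated by integration with made-up constants; noise was put on by code.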